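**Retrosynthetic overview**

1. The nine benzyl ethers come off last. Before that, the interflavanyl bond C4(upper)–C6(lower) is made by adding the 6-lithio lower flavan to the upper flavan-4-one and reducing the tertiary benzylic alcohol with hydride delivered anti to the 3-benzyloxy group, which gives the 3,4-cis upper unit.
2. Both halves come from one racemic trans-3-O-benzyl-dihydroflavonol, because the upper unit is 2S and the lower unit 2R. A transfer-hydrogenation resolution sends the unreduced (2S,3S)-ketone to the upper half and the reduced (2R)-alcohol to the lower half. In the lower half, dehydration to the 3-benzyloxy-2H-chromene and hydroboration reset C3 to cis and install the 4β-oxygen.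
3. Key disconnection: ring C of the dihydroflavonol is opened at O1–C8a and at C2–C3, leading back to an α-benzyloxy 2'-fluoroacetophenone and 4-benzyloxybenzaldehyde (aldol addition, then fluoride displacement, in one pot).
4. Enabling feature: in ring C, C4 lies between C3 and the ring-A carbon C4a. At the chroman-4-one oxidation level the C4 carbonyl makes C3 an enolisable carbon and places C8a ortho to an acyl group, while O1–C2 is a latent aldehyde C=O. The same carbonyl later receives the lower unit and is reduced away.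
5. Ring order: rings A and B are bought as arenes; ring C of both units is closed in the key step; the interflavanyl bond is formed last.

Key step: step 3

Remark: the target is read as upper unit (2S,3R,4R; 2,3-trans-3,4-cis) and lower unit (2R,3R,4S; 2,3-cis-3,4-trans); 1, 2, 4 and 8 are taken as catalogue compounds, and racemates are written as both enantiomers joined by a dot.

**Route**

Step 1
Reactants: 1 3-fluorocatechol; 2 benzyl bromide
Product: 3 1,2-bis(benzyloxy)-3-fluorobenzene
Conditions: BnBr (2.2 equiv), K2CO3, DMF, 60 °C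
Reagents that add atoms: benzyl bromide (2), BrCc1ccccc1
Why: Williamson ether synthesis on both phenols; benzyl is the only protecting group of the route and all benzyl ethers are removed together in the last step.

Step 2
Reactants: 3 1,2-bis(benzyloxy)-3-fluorobenzene; 4 2-(benzyloxy)-N-methoxy-N-methylacetamide
Product: 7 2-(benzyloxy)-1-[3,4-bis(benzyloxy)-2-fluorophenyl]ethan-1-one, via aryllithium 5 (not isolated), via lithium hemiaminal alkoxide 6 (not isolated)
Conditions: n-BuLi, THF, −78 °C; then 4, −78 °C; H2O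
Reagents that add atoms: none
Why: Directed ortho-metalation followed by Weinreb ketone synthesis; fluorine acidifies the adjacent ring C–H so lithiation should occur ortho to F (kept at −78 °C to avoid loss of LiF), and the chelated tetrahedral adduct collapses to the ketone only on work-up.

Step 3
Reactants: 7 2-(benzyloxy)-1-[3,4-bis(benzyloxy)-2-fluorophenyl]ethan-1-one; 8 4-(benzyloxy)benzaldehyde
Product: 11 rac-trans-3,7,8-tris(benzyloxy)-2-[4-(benzyloxy)phenyl]chroman-4-one [(2S,3S) and (2R,3R)], via potassium enolate 9 (not isolated), via potassium aldolate 10 (not isolated)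
Conditions: KN(SiMe3)2 (1.0 equiv), THF, −78 °C; 8 (1.5 equiv); then 18-crown-6, DMF, −78 → 50 °C
Reagents that add atoms: none
Why: KN(SiMe3)2 gives enolate 9, whose C3 adds reversibly to the aldehyde carbon of 8 (C2–C3 bond, aldolate 10); the alkoxide oxygen O1 then attacks C8a, which bears fluoride ortho to the C4 carbonyl, in an intramolecular addition–elimination SNAr (O1–C8a bond) that is irreversible and so pulls the aldol equilibrium forward. The closest known reaction types are the aldol addition of α-alkoxy aryl ketones to aromatic aldehydes and the alkoxide SNAr cyclisation of β-hydroxy 2'-fluoroaryl ketones to chroman-4-ones, merged here into one pot. Ring C closes as a six-membered ring by attack of O1 on the sp2 carbon C8a, formally 6-endo-trig with respect to the C4a=C8a bond conjugated to the C4 carbonyl, an allowed mode and the usual one for chromanone-forming O-arylation. C2 and C3 are created without absolute control, which is wanted because the upper unit needs the (2S,3S)- and the lower unit the (2R,3R)-enantiomer (sorted in step 4); their relative configuration is under thermodynamic control, since C3 is α to the ketone and should equilibrate through the enolate (KF/18-crown-6 as base) to the 2,3-trans isomer with aryl and benzyloxy both equatorial. The step needs cyclisation through the β-oxygen only and ring closure faster than loss of water to the enone: the α-oxygen is capped as its benzyl ether so no five-membered benzofuranone can form, and stoichiometric base in an aprotic medium leaves a crown-ether-activated potassium alkoxide with no proton source for hydroxide loss. Fluoride and the C4 carbonyl are the only activating elements and both are removed again, fluoride in this step and the carbonyl in steps 4–5 (lower unit) and 9–10 (upper unit).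

Step 4
Reactants: 11 rac-trans-3,7,8-tris(benzyloxy)-2-[4-(benzyloxy)phenyl]chroman-4-one
Product: 12 (2S,3S)-3,7,8-tris(benzyloxy)-2-[4-(benzyloxy)phenyl]chroman-4-one (unreduced enantiomer, recovered); 13 (2R,3S,4R)-3,7,8-tris(benzyloxy)-2-[4-(benzyloxy)phenyl]chroman-4-ol (reduced enantiomer)
Conditions: RuCl[(S,S)-TsDPEN](p-cymene) (1 mol %), HCO2H/Et3N (5:2), EtOAc, 25 °C, stopped near half conversion; chromatography
Reagents that add atoms: none
Why: Noyori–Ikariya asymmetric transfer hydrogenation run as a kinetic resolution, a known way to resolve racemic flavanones; the (S,S)-catalyst delivers hydride to the carbonyl face that is the axial, unhindered face only in the (2R,3R)-enantiomer (giving the 2,4-cis alcohol), so the (2S,3S)-ketone should be left, both products are used, and the new C4 centre of 13 is erased in step 5.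

Step 5
Reactants: 13 (2R,3S,4R)-3,7,8-tris(benzyloxy)-2-[4-(benzyloxy)phenyl]chroman-4-ol
Product: 15 (2R)-3,7,8-tris(benzyloxy)-2-[4-(benzyloxy)phenyl]-2H-chromene, via sulfamate ester 14 (not isolated)
Conditions: Burgess reagent (Et3N+SO2N−CO2Me), toluene, 60 °C
Reagents that add atoms: none
Why: Burgess dehydration (syn elimination through the C4 sulfamate); H3 is the only β-hydrogen and is cis to the C4 oxygen in 13, so the enol ether should form under neutral conditions that spare it, with C3 erased on purpose and C2 untouched.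

Step 6
Reactants: 15 (2R)-3,7,8-tris(benzyloxy)-2-[4-(benzyloxy)phenyl]-2H-chromene
Product: 17 (2R,3R,4S)-3,7,8-tris(benzyloxy)-2-[4-(benzyloxy)phenyl]chroman-4-ol, via alkylborane 16 (not isolated)
Conditions: BH3·THF, THF, 0 °C; then NaOH, H2O2, 0 → 25 °C
Reagents that add atoms: hydrogen peroxide, OO
Why: Hydroboration–oxidation of an enol ether; boron should go to C4 (the carbon β to the ether oxygen) and H to C3 in a syn addition on the face opposite the pseudo-axial 2-aryl group, which sets C3 (benzyloxy cis to aryl) and C4 (oxygen trans to benzyloxy), the oxidation proceeds with retention, and the trans arrangement of boron and benzyloxy disfavours syn β-elimination.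

Step 7
Reactants: 17 (2R,3R,4S)-3,7,8-tris(benzyloxy)-2-[4-(benzyloxy)phenyl]chroman-4-ol; 2 benzyl bromide
Product: 19 (2R,3R,4S)-3,4,7,8-tetrakis(benzyloxy)-2-[4-(benzyloxy)phenyl]chromane, via sodium alkoxide 18 (not isolated)
Conditions: NaH, BnBr, n-Bu4NI (cat.), DMF, 0 → 25 °C
Reagents that add atoms: benzyl bromide (2), BrCc1ccccc1
Why: Williamson ether synthesis on the secondary alkoxide; no stereocentre is touched.

Step 8
Reactants: 19 (2R,3R,4S)-3,4,7,8-tetrakis(benzyloxy)-2-[4-(benzyloxy)phenyl]chromane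
Product: 20 (2R,3R,4S)-3,4,7,8-tetrakis(benzyloxy)-2-[4-(benzyloxy)phenyl]-6-bromochromane
Conditions: NBS (1.0 equiv), CH2Cl2, −20 °C, dark
Reagents that add atoms: N-bromosuccinimide, O=C1CCC(=O)N1Br
Why: Electrophilic aromatic bromination; C6 of ring A is para to O1 and ortho to the 7-benzyloxy group, whereas C5 is activated only by the flanked, twisted 8-benzyloxy group and is shielded by the peri 4-benzyloxy group, and ring B carries a single ether oxygen.

Step 9
Reactants: 20 (2R,3R,4S)-3,4,7,8-tetrakis(benzyloxy)-2-[4-(benzyloxy)phenyl]-6-bromochromane; 12 (2S,3S)-3,7,8-tris(benzyloxy)-2-[4-(benzyloxy)phenyl]chroman-4-one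
Product: 23 (2S,3S)-3,7,8-tris(benzyloxy)-2-[4-(benzyloxy)phenyl]-4-[(2R,3R,4S)-3,4,7,8-tetrakis(benzyloxy)-2-[4-(benzyloxy)phenyl]chroman-6-yl]chroman-4-ol (C4 carbinol configuration not defined), via aryllithium 21 (not isolated), via lithium alkoxide 22 (not isolated)
Conditions: n-BuLi, THF, −78 °C; then 12, −78 °C; H2O
Reagents that add atoms: none
Why: Bromine–lithium exchange then 1,2-addition of the aryllithium to the ketone, a known way to attach an aryl group to C4 of 3-O-protected flavan-4-ones; at −78 °C addition should outrun enolisation at C3, and the configuration of the new carbinol carbon is irrelevant because it is planarised in step 10.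

Step 10
Reactants: 23 tertiary alcohol (as in step 9)
Product: 25 (2R,3R,4S)-3,4,7,8-tetrakis(benzyloxy)-2-[4-(benzyloxy)phenyl]-6-[(2S,3R,4S)-3,7,8-tris(benzyloxy)-2-[4-(benzyloxy)phenyl]chroman-4-yl]chromane, via benzylic carbocation 24 (not isolated)
Conditions: n-Bu3SnH, CF3CO2H, CH2Cl2, −40 → 0 °C
Reagents that add atoms: none
Why: Ionic hydrogenation (SN1 ionisation, then hydride capture), known for 4-aryl-flavan-4-ols; the doubly aryl-stabilised tertiary cation should form under acid too weak and too cold to ionise the secondary 4-benzyloxy group of the lower unit, and the stannane should deliver hydride to the planar C4 on the face anti to the adjacent 3-benzyloxy group, leaving the aryl group cis to it (upper C4 set; its descriptor reads S in 25 and R in 26 only because the priority order changes on debenzylation).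

Step 11
Reactants: 25 nona-O-benzyl derivative of the target
Product: 26 (2R,3R,4S)-2-(4-hydroxyphenyl)-6-[(2S,3R,4R)-3,7,8-trihydroxy-2-(4-hydroxyphenyl)chroman-4-yl]chromane-3,4,7,8-tetrol
Conditions: H2 (1 atm), Pd(OH)2/C, THF/MeOH, 25 °C
Reagents that add atoms: none
Why: Hydrogenolysis of the nine primary benzyl ethers under neutral conditions; the ring C–O bonds at C2 and C4 are hindered secondary benzylic bonds on electron-rich rings and should cleave much more slowly, so no stereocentre is affected.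

**Compound list**

1 | 3-fluorocatechol | Oc1cccc(F)c1O | starting material
2 | benzyl bromide | BrCc1ccccc1 | starting material
3 | 1,2-bis(benzyloxy)-3-fluorobenzene | Fc1cccc(OCc2ccccc2)c1OCc1ccccc1 | intermediate
4 | 2-(benzyloxy)-N-methoxy-N-methylacetamide | CON(C)C(=O)COCc1ccccc1 | starting material
5 | [3,4-bis(benzyloxy)-2-fluorophenyl]lithium | [Li]c1ccc(OCc2ccccc2)c(OCc2ccccc2)c1F | intermediate
6 | lithium 2-(benzyloxy)-1-[3,4-bis(benzyloxy)-2-fluorophenyl]-1-[methoxy(methyl)amino]ethan-1-olate | [Li+].[O-]C(COCc1ccccc1)(N(C)OC)c1ccc(OCc2ccccc2)c(OCc2ccccc2)c1F | intermediate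
7 | 2-(benzyloxy)-1-[3,4-bis(benzyloxy)-2-fluorophenyl]ethan-1-one | O=C(COCc1ccccc1)c1ccc(OCc2ccccc2)c(OCc2ccccc2)c1F | intermediate
8 | 4-(benzyloxy)benzaldehyde | O=Cc1ccc(OCc2ccccc2)cc1 | starting material
9 | potassium (Z)-enolate of 7 (geometry assumed, not decisive) | [K+].[O-]/C(=C\OCc1ccccc1)c1ccc(OCc2ccccc2)c(OCc2ccccc2)c1F | intermediate
10 | potassium 2-(benzyloxy)-3-[3,4-bis(benzyloxy)-2-fluorophenyl]-1-[4-(benzyloxy)phenyl]-3-oxopropan-1-olate (racemic, syn/anti mixture, centres unspecified) | [K+].[O-]C(c1ccc(OCc2ccccc2)cc1)C(OCc1ccccc1)C(=O)c1ccc(OCc2ccccc2)c(OCc2ccccc2)c1F | intermediate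
11 | rac-trans-3,7,8-tris(benzyloxy)-2-[4-(benzyloxy)phenyl]chroman-4-one, (2S,3S) and (2R,3R) | O=C1[C@@H](OCc2ccccc2)[C@H](c2ccc(OCc3ccccc3)cc2)Oc2c1ccc(OCc1ccccc1)c2OCc1ccccc1.O=C1[C@H](OCc2ccccc2)[C@@H](c2ccc(OCc3ccccc3)cc2)Oc2c1ccc(OCc1ccccc1)c2OCc1ccccc1 | intermediate
12 | (2S,3S)-3,7,8-tris(benzyloxy)-2-[4-(benzyloxy)phenyl]chroman-4-one | O=C1[C@@H](OCc2ccccc2)[C@H](c2ccc(OCc3ccccc3)cc2)Oc2c1ccc(OCc1ccccc1)c2OCc1ccccc1 | intermediate
13 | (2R,3S,4R)-3,7,8-tris(benzyloxy)-2-[4-(benzyloxy)phenyl]chroman-4-ol (2,3-trans-3,4-trans) | O[C@H]1[C@H](OCc2ccccc2)[C@@H](c2ccc(OCc3ccccc3)cc2)Oc2c1ccc(OCc1ccccc1)c2OCc1ccccc1 | intermediate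
14 | triethylammonium salt of the C4 O-[N-(methoxycarbonyl)sulfamate] of 13 (configuration of 13) | CC[NH+](CC)CC.COC(=O)[N-]S(=O)(=O)O[C@H]1[C@H](OCc2ccccc2)[C@@H](c2ccc(OCc3ccccc3)cc2)Oc2c1ccc(OCc1ccccc1)c2OCc1ccccc1 | intermediate
15 | (2R)-3,7,8-tris(benzyloxy)-2-[4-(benzyloxy)phenyl]-2H-chromene | C1=C(OCc2ccccc2)[C@@H](c2ccc(OCc3ccccc3)cc2)Oc2c1ccc(OCc1ccccc1)c2OCc1ccccc1 | intermediate
16 | C4 alkylborane (17 with BH2 in place of OH, same configuration) | [BH2][C@@H]1[C@@H](OCc2ccccc2)[C@@H](c2ccc(OCc3ccccc3)cc2)Oc2c1ccc(OCc1ccccc1)c2OCc1ccccc1 | intermediate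
17 | (2R,3R,4S)-3,7,8-tris(benzyloxy)-2-[4-(benzyloxy)phenyl]chroman-4-ol (2,3-cis-3,4-trans) | O[C@@H]1[C@@H](OCc2ccccc2)[C@@H](c2ccc(OCc3ccccc3)cc2)Oc2c1ccc(OCc1ccccc1)c2OCc1ccccc1 | intermediate
18 | sodium alkoxide of 17 | [Na+].[O-][C@@H]1[C@@H](OCc2ccccc2)[C@@H](c2ccc(OCc3ccccc3)cc2)Oc2c1ccc(OCc1ccccc1)c2OCc1ccccc1 | intermediate
19 | (2R,3R,4S)-3,4,7,8-tetrakis(benzyloxy)-2-[4-(benzyloxy)phenyl]chromane | O(Cc1ccccc1)[C@@H]1[C@@H](OCc2ccccc2)[C@@H](c2ccc(OCc3ccccc3)cc2)Oc2c1ccc(OCc1ccccc1)c2OCc1ccccc1 | intermediate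
20 | (2R,3R,4S)-3,4,7,8-tetrakis(benzyloxy)-2-[4-(benzyloxy)phenyl]-6-bromochromane | O(Cc1ccccc1)[C@@H]1[C@@H](OCc2ccccc2)[C@@H](c2ccc(OCc3ccccc3)cc2)Oc2c1cc(Br)c(OCc1ccccc1)c2OCc1ccccc1 | intermediate
21 | 6-lithio derivative of 19 | O(Cc1ccccc1)[C@@H]1[C@@H](OCc2ccccc2)[C@@H](c2ccc(OCc3ccccc3)cc2)Oc2c1cc([Li])c(OCc1ccccc1)c2OCc1ccccc1 | intermediate
22 | lithium alkoxide of 23 | [Li+].C(c1ccccc1)Oc1ccc([C@H]2Oc3c(cc(C4([O-])c5ccc(OCc6ccccc6)c(OCc6ccccc6)c5O[C@@H](c5ccc(OCc6ccccc6)cc5)[C@@H]4OCc4ccccc4)c(OCc4ccccc4)c3OCc3ccccc3)[C@H](OCc3ccccc3)[C@H]2OCc2ccccc2)cc1 | intermediate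
23 | (2S,3S)-3,7,8-tris(benzyloxy)-2-[4-(benzyloxy)phenyl]-4-[(2R,3R,4S)-3,4,7,8-tetrakis(benzyloxy)-2-[4-(benzyloxy)phenyl]chroman-6-yl]chroman-4-ol (carbinol C4 not defined) | C(c1ccccc1)Oc1ccc([C@H]2Oc3c(cc(C4(O)c5ccc(OCc6ccccc6)c(OCc6ccccc6)c5O[C@@H](c5ccc(OCc6ccccc6)cc5)[C@@H]4OCc4ccccc4)c(OCc4ccccc4)c3OCc3ccccc3)[C@H](OCc3ccccc3)[C@H]2OCc2ccccc2)cc1 | intermediate
24 | upper-unit C4 carbocation of 23 (trifluoroacetate ion pair) | [O-]C(=O)C(F)(F)F.C(c1ccccc1)Oc1ccc([C@H]2Oc3c(cc([C+]4c5ccc(OCc6ccccc6)c(OCc6ccccc6)c5O[C@@H](c5ccc(OCc6ccccc6)cc5)[C@@H]4OCc4ccccc4)c(OCc4ccccc4)c3OCc3ccccc3)[C@H](OCc3ccccc3)[C@H]2OCc2ccccc2)cc1 | intermediate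
25 | nona-O-benzyl derivative of the target; upper unit (2S,3R,4S), lower unit (2R,3R,4S) | C(c1ccccc1)Oc1ccc([C@H]2Oc3c(cc([C@@H]4c5ccc(OCc6ccccc6)c(OCc6ccccc6)c5O[C@@H](c5ccc(OCc6ccccc6)cc5)[C@@H]4OCc4ccccc4)c(OCc4ccccc4)c3OCc3ccccc3)[C@H](OCc3ccccc3)[C@H]2OCc2ccccc2)cc1 | intermediate
26 | (2R,3R,4S)-2-(4-hydroxyphenyl)-6-[(2S,3R,4R)-3,7,8-trihydroxy-2-(4-hydroxyphenyl)chroman-4-yl]chromane-3,4,7,8-tetrol; upper unit (2S,3R,4R), lower unit (2R,3R,4S) | Oc1ccc([C@H]2Oc3c(cc([C@@H]4c5ccc(O)c(O)c5O[C@@H](c5ccc(O)cc5)[C@@H]4O)c(O)c3O)[C@H](O)[C@H]2O)cc1 | target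

**Step count and risks**

Total steps: 11. Longest linear sequence: 11 steps (1 → 3 → 7 → 11 → 13 → 15 → 17 → 19 → 20 → 23 → 25 → 26); the upper-unit ketone 12 is taken from the same material in step 4 and enters at step 9.

Steps most likely to fail:

Step 10. The acid needed to ionise the tertiary alcohol may also ionise the secondary C4 benzyl ether of the lower unit, which would then be reduced to a methylene group. The cation may also be captured from both faces or lose H3 to give the enol ether. The fallback replaces the ionic reduction by a radical one and sets out from 23. Its potassium alkoxide (KN(SiMe3)2, THF, −78 °C) is acylated with methyl chlorooxoacetate to give the C4 methyl oxalate ester F5. This is deoxygenated with n-Bu3SnH and AIBN in toluene at 100 °C (Barton–McCombie-type radical deoxygenation of a tertiary oxalate). The bis-benzylic C4 radical should take hydrogen from the stannane on the face anti to the 3-benzyloxy group, and no acid is present. The route is rejoined at 25.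

Step 6. Boron may add to C3 instead of C4 under the influence of the electron-rich ring A, or the β-benzyloxy borane may undergo β-elimination before oxidation. The fallback sets out from 15. Mild hydrolysis of the enol ether (oxalic acid, wet THF, 25 °C) should give (2R)-7,8-bis(benzyloxy)-2-[4-(benzyloxy)phenyl]chroman-3-one F2. Reduction with LiBH(s-Bu)3 in THF at −78 °C, with hydride adding anti to the 2-aryl group, should give the 2,3-cis alcohol (2R,3R)-7,8-bis(benzyloxy)-2-[4-(benzyloxy)phenyl]chroman-3-ol F3. Benzylation (NaH, BnBr, DMF) gives (2R,3R)-3,7,8-tris(benzyloxy)-2-[4-(benzyloxy)phenyl]chromane F4. Oxidation with DDQ in the presence of benzyl alcohol (CH2Cl2, 25 °C) then generates the C4 benzylic cation, which benzyl alcohol should capture trans to the 3-benzyloxy group, as is known for 2,3-cis flavan-3-ol ethers. The route is rejoined at 19.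

Step 3. Loss of water from the aldol stage to the α-benzyloxy enone, or retro-aldol cleavage, may outrun the ring closure, so that no chromanone accumulates. The fallback separates the two bond formations and sets out from 7 and 8. A kinetic boron aldol reaction (Bu2BOTf, i-Pr2NEt, CH2Cl2, −78 °C; then 8; pH 7 buffer/H2O2 work-up) gives the isolated β-hydroxy ketone 2-(benzyloxy)-1-[3,4-bis(benzyloxy)-2-fluorophenyl]-3-[4-(benzyloxy)phenyl]-3-hydroxypropan-1-one F1; either diastereomer serves. NaH in THF/DMF (0 → 25 °C) then closes ring C by the same fluoride displacement, with C3 equilibrating to trans. The route is rejoined at 11.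

**Further compounds**

F1 | step 3 | 2-(benzyloxy)-1-[3,4-bis(benzyloxy)-2-fluorophenyl]-3-[4-(benzyloxy)phenyl]-3-hydroxypropan-1-one (racemic, diastereomer mixture, centres unspecified) | OC(c1ccc(OCc2ccccc2)cc1)C(OCc1ccccc1)C(=O)c1ccc(OCc2ccccc2)c(OCc2ccccc2)c1F
F2 | step 6 | (2R)-7,8-bis(benzyloxy)-2-[4-(benzyloxy)phenyl]chroman-3-one | C1C(=O)[C@@H](c2ccc(OCc3ccccc3)cc2)Oc2c1ccc(OCc1ccccc1)c2OCc1ccccc1
F3 | step 6 | (2R,3R)-7,8-bis(benzyloxy)-2-[4-(benzyloxy)phenyl]chroman-3-ol | C1[C@@H](O)[C@@H](c2ccc(OCc3ccccc3)cc2)Oc2c1ccc(OCc1ccccc1)c2OCc1ccccc1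
F4 | step 6 | (2R,3R)-3,7,8-tris(benzyloxy)-2-[4-(benzyloxy)phenyl]chromane | C1[C@@H](OCc2ccccc2)[C@@H](c2ccc(OCc3ccccc3)cc2)Oc2c1ccc(OCc1ccccc1)c2OCc1ccccc1
F5 | step 10 | methyl oxalate ester of 23 at the tertiary C4 oxygen (carbinol C4 not defined) | C(c1ccccc1)Oc1ccc([C@H]2Oc3c(cc(C4(OC(=O)C(=O)OC)c5ccc(OCc6ccccc6)c(OCc6ccccc6)c5O[C@@H](c5ccc(OCc6ccccc6)cc5)[C@@H]4OCc4ccccc4)c(OCc4ccccc4)c3OCc3ccccc3)[C@H](OCc3ccccc3)[C@H]2OCc2ccccc2)cc1
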